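**Assumption (one line):** drimane-type numbering is used throughout (decalin C1–C10, C11 = benzylic CH2), and the target is taken exactly as drawn: trans-decalin, 10β-CH3, 5α-H, 9β-CH2Ar, 4α-CH3 / 4β-(4-methylpent-3-enyl), i.e. (4R,5S,9S,10S).

## Retrosynthetic overview

1. Jaspic acid ⇒ global O-demethylation and Δ2 hydrogenation ⇒ C11–aryl bond by B-alkyl Suzuki coupling of a 9-exo-methylene diene; the hydroboration sets C9.
2. 4β-Homoprenyl ⇒ Wittig on a 4β-CH2CH2CHO, made from a 4β-O-allyl ether by [2,3]-Wittig then anionic oxy-Cope rearrangement (C–O replaced by C–C with net retention; this is the key C4–C bond).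
3. 4β-Alkoxide / 4α-CH3 ⇒ α-face MeMgBr addition to a ring-A enone.
4. Ring A ⇒ intramolecular aldol condensation of the keto-aldehyde from ozonolysis of 6-allyl-6-methylcarvone.
5. Ring B and C5 ⇒ (R)-carvone; C10 ⇒ two enolate alkylations (second one trans to isopropenyl). Ring order: B (bought), then A; the arene is bought.

## Route

**Step 1**
Reactants: 1 (R)-(−)-carvone; 2 iodomethane
Product: 3 (5R,6S)-6-methylcarvone (trans major; the minor C6 epimer converges in Step 2)
Conditions: LDA, THF, −78 °C; MeI, −78 → 0 °C
Reagents that add atoms: iodomethane, CI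
Why: Kinetic α′-enolate alkylation installs the future C10 methyl; the new centre is re-enolised in Step 2, so its configuration is irrelevant.

**Step 2**
Reactants: 3; 4 allyl bromide
Product: 5 (5S,6S)-6-allyl-6-methylcarvone (allyl trans, CH3 cis to isopropenyl)
Conditions: LDA, THF, −78 °C; allyl bromide, DMPU, −78 → 0 °C
Reagents that add atoms: allyl bromide, C=CCBr
Why: Enolate alkylation occurs anti to the pseudoaxial isopropenyl group on the adjacent carbon, so the carvone stereocentre sets the C10 quaternary centre.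

**Step 3**
Reactants: 5; 6 ozone
Product: 7 2-[(1S,6R)-6-acetyl-1,3-dimethyl-2-oxocyclohex-3-en-1-yl]acetaldehyde
Conditions: O3, CH2Cl2/MeOH, −78 °C (Sudan III end-point); Me2S
Reagents that add atoms: ozone, [O-][O+]=O
Why: Electrophilic ozonolysis cleaves the two isolated alkenes (isopropenyl → acetyl, allyl → CH2CHO) while the electron-poor enone C=C is left intact.

**Step 4**
Reactants: 7
Product: 8 trans-fused ring-A enone: (4aS,8aR)-4a,6-dimethyl-4,4a,8,8a-tetrahydronaphthalene-1,5-dione (drimane numbering: 4-oxo-Δ2, 9-oxo-Δ7, 8-CH3, 10β-CH3, 5α-H)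
Conditions: piperidine, AcOH, PhH, reflux (−H2O)
Reagents that add atoms: none
Why: Intramolecular aldol condensation of the acetyl CH3 onto the aldehyde is the only six-ring mode and closes ring A; C5 and C10 are already set, and the trans fusion at the epimerisable C5 is expected to be the more stable one.

**Step 5**
Reactants: 8; 9 methylmagnesium bromide
Product: 10 4β-hydroxy-4α,8,10β-trimethyl-5α-decalin-2,7-dien-9-one
Conditions: MeMgBr (1.1 equiv), CeCl3, THF, −78 °C
Reagents that add atoms: methylmagnesium bromide, C[Mg]Br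
Why: Chemoselective 1,2-addition to the less hindered C4 carbonyl (C9 is flanked by a quaternary carbon and an α-methyl alkene); attack is from the α face, away from the 1,3-diaxial C10 methyl, giving 4α-CH3 / 4β-OH.

**Step 6**
Reactants: 10; 11 methyltriphenylphosphonium bromide
Product: 12 4β-hydroxy-4α,8,10β-trimethyl-9-methylene-5α-decalin-2,7-diene
Conditions: Ph3PCH3Br, KOt-Bu (excess), toluene, 90 °C
Reagents that add atoms: methyltriphenylphosphonium bromide, C[P+](c1ccccc1)(c1ccccc1)c1ccccc1.[Br-]
Why: Wittig methylenation of the hindered C9 ketone introduces C11 and removes the only carbonyl before the organolithium steps (excess ylide covers the free OH).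

**Step 7**
Reactants: 12; 4 allyl bromide
Product: 13 4β-allyloxy-4α,8,10β-trimethyl-9-methylene-5α-decalin-2,7-diene
Conditions: KH, allyl bromide, THF, 0 °C → rt
Reagents that add atoms: allyl bromide, C=CCBr
Why: Williamson etherification of the tertiary potassium alkoxide gives the bis-allylic ether; no stereocentre changes.

**Step 8**
Reactants: 13
Product: 14 2β-(1-hydroxyprop-2-en-1-yl)-4,8,10β-trimethyl-9-methylene-5α-decalin-3,7-diene (carbinol epimers; both are used)
Conditions: n-BuLi, THF, −78 → −30 °C
Reagents that add atoms: none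
Why: [2,3]-Wittig rearrangement of the α-lithiated allyl ether is suprafacial across the ring allyl unit, so the C4β–O bond is traded for a C2β–C bond and a Δ3 alkene.

**Step 9**
Reactants: 14
Product: 15 3-[4α,8,10β-trimethyl-9-methylene-5α-decalin-2,7-dien-4β-yl]propanal
Conditions: KH, 18-crown-6, THF, rt → 50 °C; aq. NH4Cl
Reagents that add atoms: none
Why: Anionic oxy-Cope [3,3] rearrangement moves the three-carbon unit suprafacially from C2β back to C4β; net, the C4–O bond of 10 is replaced by C4–C with retention, which sets the C4 quaternary centre (4α-CH3, 4β-chain).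

**Step 10**
Reactants: 15; 16 isopropyltriphenylphosphonium iodide
Product: 17 4β-(4-methylpent-3-enyl)-4α,8,10β-trimethyl-9-methylene-5α-decalin-2,7-diene
Conditions: i-PrPPh3I, n-BuLi, THF, −78 °C → rt
Reagents that add atoms: isopropyltriphenylphosphonium iodide, CC(C)[P+](c1ccccc1)(c1ccccc1)c1ccccc1.[I-]
Why: Wittig olefination of the aldehyde with the isopropylidene ylide completes the homoprenyl chain.

**Step 11**
Reactants: 17; 18 methyl 3-bromo-4-methoxybenzoate
Product: 19 methyl 4-methoxy-3-{[4β-(4-methylpent-3-enyl)-4α,8,10β-trimethyl-5α-decalin-2,7-dien-9β-yl]methyl}benzoate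
Conditions: 9-BBN (1.2 equiv), THF, 0 °C → rt; then 18, Pd(dppf)Cl2, AsPh3, aq. Cs2CO3, DMF, 60 °C
Reagents that add atoms: methyl 3-bromo-4-methoxybenzoate, COC(=O)c1ccc(OC)c(Br)c1 (9-BBN leaves only H)
Why: 9-BBN adds to the terminal 1,1-disubstituted alkene in preference to the hindered ring and trisubstituted alkenes, delivering H to C9 from the α face (anti to the C10 methyl) to give 9β-CH2B; B-alkyl Suzuki–Miyaura coupling then forms C11–aryl.

**Step 12**
Reactants: 19
Product: 20 methyl 4-methoxy-3-{[4β-(4-methylpent-3-enyl)-4α,8,10β-trimethyl-5α-decalin-7-en-9β-yl]methyl}benzoate (jaspic acid methyl ester methyl ether)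
Conditions: H2 (1 atm), RhCl(PPh3)3, PhH/EtOH, rt
Reagents that add atoms: none
Why: Wilkinson hydrogenation reduces the cis-disubstituted Δ2 alkene and leaves the two trisubstituted alkenes (Δ7 and side chain), the arene and the ester untouched.

**Step 13**
Reactants: 20
Product: 21 jaspic acid
Conditions: NaSEt, DMF, 130 °C; then dilute HCl, 0 °C
Reagents that add atoms: none
Why: Thiolate SN2 demethylation cleaves both the methyl ester and the aryl methyl ether in one operation without touching the alkenes or stereocentres.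

## Compound list

1 | (R)-(−)-carvone | CC1=CC[C@H](CC1=O)C(C)=C | starting material
2 | iodomethane | CI | starting material
3 | (5R,6S)-6-methylcarvone | C[C@@H]1C(=O)C(C)=CC[C@H]1C(C)=C | intermediate
4 | allyl bromide | C=CCBr | starting material
5 | (5S,6S)-6-allyl-6-methylcarvone | C=CC[C@]1(C)C(=O)C(C)=CC[C@H]1C(C)=C | intermediate
6 | ozone | [O-][O+]=O | starting material (reagent)
7 | 2-[(1S,6R)-6-acetyl-1,3-dimethyl-2-oxocyclohex-3-en-1-yl]acetaldehyde | O=CC[C@]1(C)C(=O)C(C)=CC[C@H]1C(C)=O | intermediate
8 | (4aS,8aR)-4a,6-dimethyl-4,4a,8,8a-tetrahydronaphthalene-1,5-dione (trans) | O=C1C=CC[C@]2(C)C(=O)C(C)=CC[C@@H]12 | intermediate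
9 | methylmagnesium bromide | C[Mg]Br | starting material
10 | 4β-hydroxy-4α,8,10β-trimethyl-5α-decalin-2,7-dien-9-one | O[C@@]1(C)C=CC[C@]2(C)C(=O)C(C)=CC[C@@H]12 | intermediate
11 | methyltriphenylphosphonium bromide | C[P+](c1ccccc1)(c1ccccc1)c1ccccc1.[Br-] | starting material
12 | 4β-hydroxy-4α,8,10β-trimethyl-9-methylene-5α-decalin-2,7-diene | O[C@@]1(C)C=CC[C@]2(C)C(=C)C(C)=CC[C@@H]12 | intermediate
13 | 4β-allyloxy-4α,8,10β-trimethyl-9-methylene-5α-decalin-2,7-diene | C=CCO[C@@]1(C)C=CC[C@]2(C)C(=C)C(C)=CC[C@@H]12 | intermediate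
14 | 2β-(1-hydroxyprop-2-enyl)-4,8,10β-trimethyl-9-methylene-5α-decalin-3,7-diene | CC1=C[C@@H](C(O)C=C)C[C@]2(C)C(=C)C(C)=CC[C@@H]12 | intermediate
15 | 3-[4α,8,10β-trimethyl-9-methylene-5α-decalin-2,7-dien-4β-yl]propanal | O=CCC[C@@]1(C)C=CC[C@]2(C)C(=C)C(C)=CC[C@@H]12 | intermediate
16 | isopropyltriphenylphosphonium iodide | CC(C)[P+](c1ccccc1)(c1ccccc1)c1ccccc1.[I-] | starting material
17 | 4β-(4-methylpent-3-enyl)-4α,8,10β-trimethyl-9-methylene-5α-decalin-2,7-diene | CC(C)=CCC[C@@]1(C)C=CC[C@]2(C)C(=C)C(C)=CC[C@@H]12 | intermediate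
18 | methyl 3-bromo-4-methoxybenzoate | COC(=O)c1ccc(OC)c(Br)c1 | starting material
19 | Δ2,7-diene aryl ester (Suzuki product) | CC(C)=CCC[C@@]1(C)C=CC[C@]2(C)[C@@H](Cc3cc(C(=O)OC)ccc3OC)C(C)=CC[C@@H]12 | intermediate
20 | jaspic acid methyl ester methyl ether | CC(C)=CCC[C@@]1(C)CCC[C@]2(C)[C@@H](Cc3cc(C(=O)OC)ccc3OC)C(C)=CC[C@@H]12 | intermediate
21 | jaspic acid | CC(C)=CCC[C@@]1(C)CCC[C@]2(C)[C@@H](Cc3cc(C(=O)O)ccc3O)C(C)=CC[C@@H]12 | target

## Summary

**Total steps:** 13. **Longest linear sequence:** 13 (fully linear from (R)-carvone; all other inputs are bought).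

**Three steps most likely to fail, with fallbacks:**

1. **Step 8, [2,3]-Wittig.** The shift delivers carbon to a face that is 1,3-diaxial to the C10 methyl, a [1,2]-shift can compete, and n-BuLi may add to the exocyclic diene. Fallback: drop the carbanion chemistry. Transpose alcohol 12 to the 2β-allylic alcohol (Δ3, 4-CH3) with a Re(VII) catalyst, esterify it with 5-methylhex-4-enoic acid, run an Ireland–Claisen rearrangement to place the chain on C4β, then decarboxylate (Barton).

2. **Step 9, anionic oxy-Cope.** It forms a congested quaternary centre, and the alkoxide can instead fragment by retro-allylation. Fallback: install the whole side chain by substitution instead of rearrangement, using carbamate-directed syn-SN2′ addition of a homoprenyl cuprate to the 2β-N-phenylcarbamate of the transposed allylic alcohol.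

3. **Step 11, hydroboration / B-alkyl Suzuki.** The conjugated diene hydroborates slowly, and the β-branched neopentyl-like borane is a poor coupling partner. Fallback: oxidise the borane (H2O2/NaOH) to the C11 alcohol, then either convert it to the iodide for a Ni-catalysed reductive cross-electrophile coupling with 18, or oxidise to the C11 aldehyde, add the aryl Grignard and deoxygenate the benzylic alcohol.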